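Conventions: chain atoms C1–C6 are those of the hexyl chain of the target (C1 carries the oxazole); primed locants (O1′, C2′, N3′, C4′, C5′) belong to the central oxazole. Compounds 1–15 are defined in the steps; 15 is the target.

## Analysis of the target

The target 15 is an acyclic hexane-1,3,4,5-tetrol whose C1 is bonded to C4′ of a 2,4-disubstituted oxazole. C5′ is unsubstituted, and C2′ carries a CH2 that leads to C5 of a second, otherwise unsubstituted oxazole. O3 carries a tetradecanoyl group; O1, O4 and O5 are free. There are four stereocentres, C1 (R), C3 (S), C4 (R) and C5 (S). C3–C5 form a 2-deoxy-L-lyxo triad (C3/C4 anti, C4/C5 syn), and the C1 hydroxyl is 1,3-syn to the C3 acyloxy group. The single ester sits between free hydroxyls (1,2 to O4 and 1,3 to O1), so base invites acyl migration; with C1 at the ketone level it becomes a β-acyloxy ketone that can eliminate. The CH2 between the two oxazoles and the C2–H of the terminal oxazole are acidic, so enolate or organolithium chemistry is unsafe once the bis-oxazole exists. The difficulties are therefore the placement of one ester on one of four secondary oxygens, the 1,3-syn relation (a hydride-transfer/acyl-transfer reduction would give anti), and assembly of the bis-oxazole without base. The feature that invites the key move is the central ring itself: C4′ and C5′–H are the two carbons of a terminal alkyne, and O1′–C2′–N3′ with its CH2-oxazole arm is a primary carboxamide. The ring can thus be closed last, under neutral gold catalysis, on a chain that already carries the ester and all four stereocentres.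

## Retrosynthetic reasoning

**15 ⇒ 14.** Only O–Si at C1 and the isopropylidene bridge across O4/O5 are cut. The ester is already in place, so the last step is an acid hydrolysis and no base meets the hydroxy ester.

**14 ⇒ 10 + 12 (key disconnection).** The central oxazole is cut at C5′–O1′ and C4′–N3′. This gives terminal alkyne 10, which holds C4′, C5′ and the complete acylated, protected chain, and primary amide 12, which holds O1′, C2′, N3′ and the second oxazole. The cut is made here because the bis-oxazole then never meets a base or an organometallic reagent, and because it makes the synthesis convergent at the latest possible point. The forward reaction must oxidise the alkyne regioselectively to an α-oxo carbene equivalent, let the amide oxygen capture it, and cyclodehydrate, without disturbing C1.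

**10 ⇒ 9 ⇒ 8 ⇒ 7.** The alkyne C–H comes from a C-silyl alkyne (9) and the C1 silyl ether from propargylic alcohol 8. The C1–H bond of 8 comes from ynone 7 by a reagent-controlled reduction. Setting C1 from a ketone with a chiral catalyst removes the need for 1,3-induction, which would require a free O3.

**7 ⇒ 5 + 6.** The ester C–O bond is cut. In 5 the C3 hydroxyl is the only free hydroxyl (O4/O5 are in the acetonide, C1 is a ketone), so the regiochemistry of acylation is settled by construction and not by selectivity.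

**5 ⇒ 2 + 4.** The C2–C3 bond is cut as an aldol between the enol silane 4 of an alkynyl methyl ketone and the α,β-dioxygenated aldehyde 2. The forward reaction has to set C3 anti to O4, which is the Felkin sense for a dioxolane aldehyde.

**2 ⇐ 1, 4 ⇐ 3, 12 ⇐ 11.** These are one-step adjustments of purchasable materials. Ester 1 supplies C4, C5 and C6 with both stereocentres.

## Alternatives that were turned down

Alternative 1: the textbook route cuts C2–C3 with the bis-oxazole already made. The methyl ketone A1 would be added as its enolate or enol silane to aldehyde 2 to give hydroxy ketone A2, followed by acylation with 6 and ketone reduction. It was turned down for three reasons.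
- A1 needs its own multi-step oxazole construction before the first stereocentre is made.
- Enolisation of A1 must choose between the acetyl CH3, the doubly activated CH2 between the rings and the C2–H of the terminal oxazole, whose metalation opens the ring.
- Every later step (acylation of a β-hydroxy ketone, catalytic reduction) would carry two coordinating, base-sensitive heterocycles.
It gains nothing in stereocontrol over the chosen route.

Alternative 2: a chiral-pool cut at C1–C4′. The glycal diester A3 would be converted to the bis-silylated 2-deoxy-lactone A4, a metalated oxazole made from bromide A5 would be added to give hemiketal A6, and C1 would be reduced. The C3–C5 triad would come for free, but there are four problems.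
- The pyranoid ring ties up O5 and leaves O3/O4 as the pair that must be masked together for the addition and then told apart, which is the opposite of what the target needs (ester on O3, O4/O5 free).
- The halogen–metal exchange has to be run next to the acidic inter-ring CH2.
- The 2-deoxy hemiketal A6 dehydrates easily to the glycal.
- A syn-selective reduction at C1 would need a free O3, which conflicts with having the ester there.
The step count would clearly exceed that of the chosen route.

Alternative 3: an Evans–Tishchenko reduction of A2 with the C14 aldehyde A8. Intramolecular hydride transfer within the samarium-bound hemiacetal would form the C1–H bond and the O3–acyl bond in one step and give A7. This is the most economical way to place the ester, but the bicyclic chair transition state sets the C1 hydroxyl anti to O3, so A7 is the C1 epimer of what is needed. Correction by Mitsunobu inversion at C1 would introduce a second ester that must be removed beside the tetradecanoate, and the route still inherits the problems of A1.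

Key step: step 9

Assumption: esters 1 (the acetonide methyl ester of the (2R,3S)-2,3-dihydroxybutanoic acid series, the antipode of the L-threonine-derived compound) and 11 are taken as purchasable building blocks.

Remark on descriptors: the dioxolane C4 descriptor is 4R when the neighbouring oxygen is acylated or silylated, or when the neighbour is a carbonyl carbon, and 4S when that oxygen is a free hydroxyl. This is a CIP priority effect only; the geometry never changes.

## Route

Step 1
Reactants: 1 methyl (4R,5S)-2,2,5-trimethyl-1,3-dioxolane-4-carboxylate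
Product: 2 (4R,5S)-2,2,5-trimethyl-1,3-dioxolane-4-carbaldehyde
Conditions: DIBAL-H (1.1 equiv), CH2Cl2, −78 °C; Rochelle salt work-up; used crude
Reagents that add atoms: none
Why: Partial reduction of an α-alkoxy ester, whose chelated tetrahedral aluminium adduct should survive at −78 °C and collapse to the aldehyde only on work-up; the trans-dioxolane is the more stable isomer, so C4 should not drift.

Step 2
Reactants: 3 4-(trimethylsilyl)but-3-yn-2-one
Product: 4 trimethyl{[4-(trimethylsilyl)but-1-en-3-yn-2-yl]oxy}silane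
Conditions: LDA, THF, −78 °C; then TMSCl; distillation
Reagents that add atoms: chlorotrimethylsilane, C[Si](C)(C)Cl
Why: Kinetic deprotonation of the only enolisable position (the methyl group) by a hindered amide base and O-silylation of the enolate; the C-silyl group blocks the alkyne terminus.

Step 3
Reactants: 2 (4R,5S)-2,2,5-trimethyl-1,3-dioxolane-4-carbaldehyde; 4 trimethyl{[4-(trimethylsilyl)but-1-en-3-yn-2-yl]oxy}silane
Product: 5 (5S)-5-hydroxy-5-[(4S,5S)-2,2,5-trimethyl-1,3-dioxolan-4-yl]-1-(trimethylsilyl)pent-1-yn-3-one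
Conditions: BF3·OEt2 (1.1 equiv), CH2Cl2, −78 °C; aq. NaHCO3
Reagents that add atoms: none
Why: Mukaiyama aldol through an open transition state; monodentate BF3 cannot chelate, so the enol silane should attack the aldehyde face given by the Felkin–Anh (polar) model, anti to the C4–O bond of the dioxolane, which sets C3 (S) in the required 3,4-anti relationship.

Step 4
Reactants: 5 (5S)-5-hydroxy-5-[(4S,5S)-2,2,5-trimethyl-1,3-dioxolan-4-yl]-1-(trimethylsilyl)pent-1-yn-3-one; 6 tetradecanoyl chloride
Product: 7 (1S)-3-oxo-1-[(4R,5S)-2,2,5-trimethyl-1,3-dioxolan-4-yl]-5-(trimethylsilyl)pent-4-yn-1-yl tetradecanoate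
Conditions: pyridine, CH2Cl2, 0 °C, short reaction time
Reagents that add atoms: none
Why: O-acylation of the only free hydroxyl of the molecule, so the ester can only land on O3; pyridine without a stronger base and low temperature are chosen to keep E1cB loss of the new acyloxy group slow.

Step 5
Reactants: 7 (1S)-3-oxo-1-[(4R,5S)-2,2,5-trimethyl-1,3-dioxolan-4-yl]-5-(trimethylsilyl)pent-4-yn-1-yl tetradecanoate
Product: 8 (1S,3R)-3-hydroxy-1-[(4R,5S)-2,2,5-trimethyl-1,3-dioxolan-4-yl]-5-(trimethylsilyl)pent-4-yn-1-yl tetradecanoate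
Conditions: Ru[(R,R)-TsDPEN](p-cymene) (2 mol%, base-free 16-electron amido complex), i-PrOH, rt
Reagents that add atoms: none
Why: Noyori asymmetric transfer hydrogenation of an alkynyl ketone, in which the alkyne takes the place an aryl group takes in the outer-sphere six-membered transition state, so the (R,R)-catalyst should deliver hydride to give the (R)-carbinol at C1 under reagent control, 1,3-syn to O3; the neutral medium should spare the β-acyloxy ketone, the ester and the C–Si bond.

Step 6
Reactants: 8 (1S,3R)-3-hydroxy-1-[(4R,5S)-2,2,5-trimethyl-1,3-dioxolan-4-yl]-5-(trimethylsilyl)pent-4-yn-1-yl tetradecanoate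
Product: 9 (1S,3R)-3-[(tert-butyldimethylsilyl)oxy]-1-[(4R,5S)-2,2,5-trimethyl-1,3-dioxolan-4-yl]-5-(trimethylsilyl)pent-4-yn-1-yl tetradecanoate
Conditions: TBSOTf, 2,6-lutidine, CH2Cl2, −78 °C
Reagents that add atoms: tert-butyldimethylsilyl trifluoromethanesulfonate, CC(C)(C)[Si](C)(C)OS(=O)(=O)C(F)(F)F
Why: Fast silylation of the propargylic hydroxyl with a non-nucleophilic base at low temperature, which should outrun a 1,3-acyl shift from O3 to O1; the bulky silyl ether is needed because a free propargylic hydroxyl would trap the gold carbene of step 9 intramolecularly.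

Step 7
Reactants: 9 (1S,3R)-3-[(tert-butyldimethylsilyl)oxy]-1-[(4R,5S)-2,2,5-trimethyl-1,3-dioxolan-4-yl]-5-(trimethylsilyl)pent-4-yn-1-yl tetradecanoate
Product: 10 (1S,3R)-3-[(tert-butyldimethylsilyl)oxy]-1-[(4R,5S)-2,2,5-trimethyl-1,3-dioxolan-4-yl]pent-4-yn-1-yl tetradecanoate
Conditions: AgNO3 (10 mol%), acetone/H2O, rt
Reagents that add atoms: none
Why: Silver(I)-catalysed protodesilylation of an alkynylsilane, in which π-coordination of Ag+ labilises the C(sp)–Si bond toward water and the silver acetylide is protonated; the O-silyl ether, the ester and the acetonide should not react, which is why carbonate in methanol is avoided.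

Step 8
Reactants: 11 methyl 2-(1,3-oxazol-5-yl)acetate
Product: 12 2-(1,3-oxazol-5-yl)acetamide
Conditions: NH3 (7 M in MeOH), rt
Reagents that add atoms: ammonia, N
Why: Ammonolysis of an unhindered, inductively activated methyl ester; the conditions are too weakly basic to affect the oxazole ring.

Step 9
Reactants: 10 (1S,3R)-3-[(tert-butyldimethylsilyl)oxy]-1-[(4R,5S)-2,2,5-trimethyl-1,3-dioxolan-4-yl]pent-4-yn-1-yl tetradecanoate; 12 2-(1,3-oxazol-5-yl)acetamide
Product: 14 (1S,3R)-3-[(tert-butyldimethylsilyl)oxy]-3-{2-[(1,3-oxazol-5-yl)methyl]-1,3-oxazol-4-yl}-1-[(4R,5S)-2,2,5-trimethyl-1,3-dioxolan-4-yl]propyl tetradecanoate, via keto imidate 13 (not isolated)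
Conditions: Mor-DalPhosAuOMs (5 mol%), NaBArF4 (10 mol%), 8-methylquinoline N-oxide (1.5 equiv, slow addition), 12 (2.5 equiv), PhCl, 60 °C
Reagents that add atoms: none
Why: The cationic P,N-ligated gold(I) complex activates the terminal alkyne of 10, the N-oxide adds to the internal carbon, and N–O cleavage leaves an α-oxo gold carbene on the terminal carbon. The carbonyl oxygen of amide 12 adds to the carbene carbon and protodeauration gives keto imidate 13. The imidate nitrogen then closes onto the ketone by a 5-exo-trig addition, and loss of water (which carries away the oxygen of the N-oxide) aromatises the ring; C5′–O1′ and C4′–N3′ are formed and the two halves are joined. The closest known reaction type is the gold-catalysed oxidative [3+2] annulation of terminal alkynes with primary carboxamides to 2,4-disubstituted oxazoles, in which the P,N ligand tempers the carbene enough for a weak external nucleophile to compete. No stereocentre is created; C1 only has to survive as the α-carbon of the transient ketone, which the weakly basic medium, the absence of a β-leaving group and the fast cyclodehydration should allow. The step needs oxygen delivery to the internal alkyne carbon, which the terminal alkyne secures. It also needs capture by the amide rather than by a second N-oxide or by O1, which slow N-oxide addition, the excess of amide and the bulky, proton-free silyl ether should secure. The ester and the acetonide are inert to these neutral conditions, and no base meets the acidic CH2 between the two oxazoles.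

Step 10
Reactants: 14 (1S,3R)-3-[(tert-butyldimethylsilyl)oxy]-3-{2-[(1,3-oxazol-5-yl)methyl]-1,3-oxazol-4-yl}-1-[(4R,5S)-2,2,5-trimethyl-1,3-dioxolan-4-yl]propyl tetradecanoate
Product: 15 (1R,3S,4R,5S)-1,4,5-trihydroxy-1-{2-[(1,3-oxazol-5-yl)methyl]-1,3-oxazol-4-yl}hexan-3-yl tetradecanoate
Conditions: TFA/H2O (9:1), CH2Cl2, 0 °C to rt; evaporation with toluene
Reagents that add atoms: none
Why: Acid-catalysed hydrolysis of the dioxolane and of the secondary silyl ether in one operation; acid is chosen over fluoride or base because base would trigger 1,2- and 1,3-acyl shifts, and no C–O bond at a stereocentre is broken, so all four configurations should be retained.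

## Compound list

1 | methyl (4R,5S)-2,2,5-trimethyl-1,3-dioxolane-4-carboxylate | COC(=O)[C@@H]1OC(C)(C)O[C@H]1C | starting material
2 | (4R,5S)-2,2,5-trimethyl-1,3-dioxolane-4-carbaldehyde | O=C[C@@H]1OC(C)(C)O[C@H]1C | intermediate
3 | 4-(trimethylsilyl)but-3-yn-2-one | CC(=O)C#C[Si](C)(C)C | starting material
4 | trimethyl{[4-(trimethylsilyl)but-1-en-3-yn-2-yl]oxy}silane | C=C(O[Si](C)(C)C)C#C[Si](C)(C)C | intermediate
5 | (5S)-5-hydroxy-5-[(4S,5S)-2,2,5-trimethyl-1,3-dioxolan-4-yl]-1-(trimethylsilyl)pent-1-yn-3-one | C[Si](C)(C)C#CC(=O)C[C@H](O)[C@@H]1OC(C)(C)O[C@H]1C | intermediate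
6 | tetradecanoyl chloride | CCCCCCCCCCCCCC(=O)Cl | starting material
7 | (1S)-3-oxo-1-[(4R,5S)-2,2,5-trimethyl-1,3-dioxolan-4-yl]-5-(trimethylsilyl)pent-4-yn-1-yl tetradecanoate | C[Si](C)(C)C#CC(=O)C[C@H](OC(=O)CCCCCCCCCCCCC)[C@@H]1OC(C)(C)O[C@H]1C | intermediate
8 | (1S,3R)-3-hydroxy-1-[(4R,5S)-2,2,5-trimethyl-1,3-dioxolan-4-yl]-5-(trimethylsilyl)pent-4-yn-1-yl tetradecanoate | C[Si](C)(C)C#C[C@H](O)C[C@H](OC(=O)CCCCCCCCCCCCC)[C@@H]1OC(C)(C)O[C@H]1C | intermediate
9 | (1S,3R)-3-[(tert-butyldimethylsilyl)oxy]-1-[(4R,5S)-2,2,5-trimethyl-1,3-dioxolan-4-yl]-5-(trimethylsilyl)pent-4-yn-1-yl tetradecanoate | C[Si](C)(C)C#C[C@H](O[Si](C)(C)C(C)(C)C)C[C@H](OC(=O)CCCCCCCCCCCCC)[C@@H]1OC(C)(C)O[C@H]1C | intermediate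
10 | (1S,3R)-3-[(tert-butyldimethylsilyl)oxy]-1-[(4R,5S)-2,2,5-trimethyl-1,3-dioxolan-4-yl]pent-4-yn-1-yl tetradecanoate | C#C[C@H](O[Si](C)(C)C(C)(C)C)C[C@H](OC(=O)CCCCCCCCCCCCC)[C@@H]1OC(C)(C)O[C@H]1C | intermediate
11 | methyl 2-(1,3-oxazol-5-yl)acetate | COC(=O)Cc1cnco1 | starting material
12 | 2-(1,3-oxazol-5-yl)acetamide | NC(=O)Cc1cnco1 | intermediate
13 | (3R,5S)-3-[(tert-butyldimethylsilyl)oxy]-2-oxo-5-(tetradecanoyloxy)-5-[(4R,5S)-2,2,5-trimethyl-1,3-dioxolan-4-yl]pentyl 2-(1,3-oxazol-5-yl)ethanimidate (keto imidate) | N=C(Cc1cnco1)OCC(=O)[C@H](O[Si](C)(C)C(C)(C)C)C[C@H](OC(=O)CCCCCCCCCCCCC)[C@@H]1OC(C)(C)O[C@H]1C | intermediate (not isolated)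
14 | (1S,3R)-3-[(tert-butyldimethylsilyl)oxy]-3-{2-[(1,3-oxazol-5-yl)methyl]-1,3-oxazol-4-yl}-1-[(4R,5S)-2,2,5-trimethyl-1,3-dioxolan-4-yl]propyl tetradecanoate | CCCCCCCCCCCCCC(=O)O[C@@H](C[C@@H](O[Si](C)(C)C(C)(C)C)c1coc(Cc2cnco2)n1)[C@@H]1OC(C)(C)O[C@H]1C | intermediate
15 | (1R,3S,4R,5S)-1,4,5-trihydroxy-1-{2-[(1,3-oxazol-5-yl)methyl]-1,3-oxazol-4-yl}hexan-3-yl tetradecanoate | CCCCCCCCCCCCCC(=O)O[C@@H](C[C@@H](O)c1coc(Cc2cnco2)n1)[C@H](O)[C@H](C)O | target

## Step count and least certain steps

Total step count: 10. Longest linear sequence: 8 steps (steps 1, 3, 4, 5, 6, 7, 9, 10; the sequence from 3 through step 2 is equally long).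

**Step 9 (key step).** The most likely failure is that the α-oxo gold carbene is consumed by a second N-oxide (over-oxidation to the 1,2-dicarbonyl) or by the neighbouring C1 oxygen faster than by the external amide. The propargylic oxygen makes the alkyne electron-poor, and the amide is only sparingly soluble in chlorobenzene. A slower hazard is enolisation of the transient α-silyloxy ketone, which would erode C1. Fallback, setting out from 10 and returning at 14: bromination of the alkyne C–H (NBS, cat. AgNO3, acetone) should give (1S,3R)-5-bromo-3-[(tert-butyldimethylsilyl)oxy]-1-[(4R,5S)-2,2,5-trimethyl-1,3-dioxolan-4-yl]pent-4-yn-1-yl tetradecanoate F1. Gold-catalysed hydration of the bromoalkyne should give the bromomethyl ketone (1S,3R)-5-bromo-3-[(tert-butyldimethylsilyl)oxy]-4-oxo-1-[(4R,5S)-2,2,5-trimethyl-1,3-dioxolan-4-yl]pentyl tetradecanoate F2. A silver-promoted Blümlein–Lewy (Hantzsch-type) condensation of F2 with 12 (AgSbF6, 1,2-dichloroethane, 60 °C) then closes the same oxazole and gives 14.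

**Step 3.** The most likely failure is poor facial selectivity. The only directing element is the α-oxygen of a small trans-dioxolane and the enyne nucleophile is slim, so the C3 epimer could form in a disturbing amount and be hard to remove. Fallback, setting out from 2 and returning at 7:
- Reagent-controlled Brown allylboration with the Ipc2B(allyl) antipode matched to the Felkin preference (expected to be (−)-Ipc2B(allyl)) should give (1S)-1-[(4S,5S)-2,2,5-trimethyl-1,3-dioxolan-4-yl]but-3-en-1-ol F3.
- Acylation with 6 gives (1S)-1-[(4R,5S)-2,2,5-trimethyl-1,3-dioxolan-4-yl]but-3-en-1-yl tetradecanoate F4.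
- Ozonolysis (O3, then PPh3) gives (1S)-3-oxo-1-[(4R,5S)-2,2,5-trimethyl-1,3-dioxolan-4-yl]propyl tetradecanoate F5.
- Addition of lithium (trimethylsilyl)acetylide at −78 °C gives the epimeric alcohols (1S,3RS)-3-hydroxy-1-[(4R,5S)-2,2,5-trimethyl-1,3-dioxolan-4-yl]-5-(trimethylsilyl)pent-4-yn-1-yl tetradecanoate F6.
- Dess–Martin oxidation converges both epimers on ynone 7.

**Step 4.** The most likely failure is E1cB loss of the tetradecanoate from the β-acyloxy ynone during or after acylation, because the C2 hydrogens are flanked by the ynone carbonyl. Competing 6-endo oxa-Michael closure of the free hydroxy ynone is a second drain. The elimination hazard persists, to a lesser degree, in step 5. Fallback, setting out from 5 and returning at 9, in which the ester is never β to a ketone: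
- Silylation (TESOTf, 2,6-lutidine) gives (5S)-5-[(triethylsilyl)oxy]-5-[(4R,5S)-2,2,5-trimethyl-1,3-dioxolan-4-yl]-1-(trimethylsilyl)pent-1-yn-3-one F7.
- Transfer hydrogenation as in step 5 gives (3R,5S)-5-[(triethylsilyl)oxy]-5-[(4R,5S)-2,2,5-trimethyl-1,3-dioxolan-4-yl]-1-(trimethylsilyl)pent-1-yn-3-ol F8.
- Silylation with TBSOTf gives tert-butyldimethyl{[(3R,5S)-5-[(triethylsilyl)oxy]-5-[(4R,5S)-2,2,5-trimethyl-1,3-dioxolan-4-yl]-1-(trimethylsilyl)pent-1-yn-3-yl]oxy}silane F9.
- Selective cleavage of the triethylsilyl ether (PPTS, MeOH/CH2Cl2, 0 °C) gives (1S,3R)-3-[(tert-butyldimethylsilyl)oxy]-1-[(4S,5S)-2,2,5-trimethyl-1,3-dioxolan-4-yl]-5-(trimethylsilyl)pent-4-yn-1-ol F10.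
- Acylation with 6 (pyridine, DMAP) gives 9.

**Step 10.** The most likely failure is an acid-promoted 1,2-acyl shift from O3 to the liberated O4 through the cyclic orthoacid. Slow hydrolysis of the trans-acetonide would make this worse by forcing long exposure to acid. Fallback, setting out from 14 and returning at 15, in two orthogonal, non-hydrolytic operations: buffered HF·pyridine (THF, 0 °C) should remove only the silyl ether and give (1S,3R)-3-hydroxy-3-{2-[(1,3-oxazol-5-yl)methyl]-1,3-oxazol-4-yl}-1-[(4R,5S)-2,2,5-trimethyl-1,3-dioxolan-4-yl]propyl tetradecanoate F11. BCl3 in CH2Cl2 at −78 °C then cleaves the acetonide at a temperature at which acyl migration should be frozen, and a cold aqueous quench gives 15.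

## Further compounds

F1 | step 9 | (1S,3R)-5-bromo-3-[(tert-butyldimethylsilyl)oxy]-1-[(4R,5S)-2,2,5-trimethyl-1,3-dioxolan-4-yl]pent-4-yn-1-yl tetradecanoate | BrC#C[C@H](O[Si](C)(C)C(C)(C)C)C[C@H](OC(=O)CCCCCCCCCCCCC)[C@@H]1OC(C)(C)O[C@H]1C
F2 | step 9 | (1S,3R)-5-bromo-3-[(tert-butyldimethylsilyl)oxy]-4-oxo-1-[(4R,5S)-2,2,5-trimethyl-1,3-dioxolan-4-yl]pentyl tetradecanoate | BrCC(=O)[C@H](O[Si](C)(C)C(C)(C)C)C[C@H](OC(=O)CCCCCCCCCCCCC)[C@@H]1OC(C)(C)O[C@H]1C
F3 | step 3 | (1S)-1-[(4S,5S)-2,2,5-trimethyl-1,3-dioxolan-4-yl]but-3-en-1-ol | C=CC[C@H](O)[C@@H]1OC(C)(C)O[C@H]1C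
F4 | step 3 | (1S)-1-[(4R,5S)-2,2,5-trimethyl-1,3-dioxolan-4-yl]but-3-en-1-yl tetradecanoate | C=CC[C@H](OC(=O)CCCCCCCCCCCCC)[C@@H]1OC(C)(C)O[C@H]1C
F5 | step 3 | (1S)-3-oxo-1-[(4R,5S)-2,2,5-trimethyl-1,3-dioxolan-4-yl]propyl tetradecanoate | O=CC[C@H](OC(=O)CCCCCCCCCCCCC)[C@@H]1OC(C)(C)O[C@H]1C
F6 | step 3 | (1S,3RS)-3-hydroxy-1-[(4R,5S)-2,2,5-trimethyl-1,3-dioxolan-4-yl]-5-(trimethylsilyl)pent-4-yn-1-yl tetradecanoate | C[Si](C)(C)C#CC(O)C[C@H](OC(=O)CCCCCCCCCCCCC)[C@@H]1OC(C)(C)O[C@H]1C
F7 | step 4 | (5S)-5-[(triethylsilyl)oxy]-5-[(4R,5S)-2,2,5-trimethyl-1,3-dioxolan-4-yl]-1-(trimethylsilyl)pent-1-yn-3-one | C[Si](C)(C)C#CC(=O)C[C@H](O[Si](CC)(CC)CC)[C@@H]1OC(C)(C)O[C@H]1C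
F8 | step 4 | (3R,5S)-5-[(triethylsilyl)oxy]-5-[(4R,5S)-2,2,5-trimethyl-1,3-dioxolan-4-yl]-1-(trimethylsilyl)pent-1-yn-3-ol | C[Si](C)(C)C#C[C@H](O)C[C@H](O[Si](CC)(CC)CC)[C@@H]1OC(C)(C)O[C@H]1C
F9 | step 4 | tert-butyldimethyl{[(3R,5S)-5-[(triethylsilyl)oxy]-5-[(4R,5S)-2,2,5-trimethyl-1,3-dioxolan-4-yl]-1-(trimethylsilyl)pent-1-yn-3-yl]oxy}silane | C[Si](C)(C)C#C[C@H](O[Si](C)(C)C(C)(C)C)C[C@H](O[Si](CC)(CC)CC)[C@@H]1OC(C)(C)O[C@H]1C
F10 | step 4 | (1S,3R)-3-[(tert-butyldimethylsilyl)oxy]-1-[(4S,5S)-2,2,5-trimethyl-1,3-dioxolan-4-yl]-5-(trimethylsilyl)pent-4-yn-1-ol | C[Si](C)(C)C#C[C@H](O[Si](C)(C)C(C)(C)C)C[C@H](O)[C@@H]1OC(C)(C)O[C@H]1C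
F11 | step 10 | (1S,3R)-3-hydroxy-3-{2-[(1,3-oxazol-5-yl)methyl]-1,3-oxazol-4-yl}-1-[(4R,5S)-2,2,5-trimethyl-1,3-dioxolan-4-yl]propyl tetradecanoate | CCCCCCCCCCCCCC(=O)O[C@@H](C[C@@H](O)c1coc(Cc2cnco2)n1)[C@@H]1OC(C)(C)O[C@H]1C
A1 | alternative 1 | 1-{2-[(1,3-oxazol-5-yl)methyl]-1,3-oxazol-4-yl}ethan-1-one | CC(=O)c1coc(Cc2cnco2)n1
A2 | alternative 1 | (3S)-3-hydroxy-1-{2-[(1,3-oxazol-5-yl)methyl]-1,3-oxazol-4-yl}-3-[(4S,5S)-2,2,5-trimethyl-1,3-dioxolan-4-yl]propan-1-one | O=C(C[C@H](O)[C@@H]1OC(C)(C)O[C@H]1C)c1coc(Cc2cnco2)n1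
A3 | alternative 2 | (2S,3R,4S)-2-methyl-3,4-dihydro-2H-pyran-3,4-diyl diacetate (3,4-di-O-acetyl-L-fucal) | C[C@@H]1OC=C[C@H](OC(C)=O)[C@@H]1OC(C)=O
A4 | alternative 2 | (4S,5R,6S)-6-methyl-4,5-bis[(triethylsilyl)oxy]oxan-2-one | O=C1C[C@H](O[Si](CC)(CC)CC)[C@H](O[Si](CC)(CC)CC)[C@H](C)O1
A5 | alternative 2 | 4-bromo-2-[(1,3-oxazol-5-yl)methyl]-1,3-oxazole | Brc1coc(Cc2cnco2)n1
A6 | alternative 2 | (4S,5R,6S)-6-methyl-2-{2-[(1,3-oxazol-5-yl)methyl]-1,3-oxazol-4-yl}-4,5-bis[(triethylsilyl)oxy]oxan-2-ol (anomeric mixture) | OC1(c2coc(Cc3cnco3)n2)C[C@H](O[Si](CC)(CC)CC)[C@H](O[Si](CC)(CC)CC)[C@H](C)O1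
A7 | alternative 3 | (1S,3S)-3-hydroxy-3-{2-[(1,3-oxazol-5-yl)methyl]-1,3-oxazol-4-yl}-1-[(4R,5S)-2,2,5-trimethyl-1,3-dioxolan-4-yl]propyl tetradecanoate | CCCCCCCCCCCCCC(=O)O[C@@H](C[C@H](O)c1coc(Cc2cnco2)n1)[C@@H]1OC(C)(C)O[C@H]1C
A8 | alternative 3 | tetradecanal | CCCCCCCCCCCCCC=O
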